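**Plan**
- Retrosynthesis: first the ester and protecting groups are removed. Then, in the cyclohexanone ring, the C(=O)–CH2 bond and the CH(CH3)–CH(cyclobutane) bond are cut, which releases propene. Next the two cyclobutane bonds C(=O)–CH and C(CH3)–CH(aryl) of a bicyclo[4.1.1]octan-8-one are cut (ketene + alkene). Last, the open chain is taken apart (olefination, two lactone alkylations, aldol).
- Forward: aldol, reduction and lactone alkylations build the chain. One intramolecular ketene–alkene [2+2] closes the cyclobutane and the seven-membered ring together. A radical annulation with propene then closes the six-membered ring; the esters come last.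
- Enabling feature: in the bicyclo[4.1.1]octan-8-one the CH bridge that carries the carboxyl carbon and the C=O bridge carbon face each other 1,3 across the cyclobutane (about 2.2 Å), both anti to the four-carbon bridge. As its N-aziridinyl imine the C=O carbon accepts a radical and ends as the bridgehead CH.
- Stereochemistry: the CH–OH centre comes from a catalytic asymmetric vinylogous aldol, the CH–O(angeloyl) centre from a 1,3-anti reduction, and the quaternary C(CH3)(CH2OAc) from two trans-selective lactone dianion alkylations. The three cyclobutane centres come from the cycloaddition (tether, E-alkene) and CH(CH3) from the radical ring closure.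

Key step: step 15

Remark: 1-amino-2-phenylaziridine is taken as an available reagent (two steps from styrene glycol dimesylate and hydrazine); the hydrazone is used as the mixture of C=N and aziridine isomers, which all converge in step 15.
Remark: the methyl-bearing centre made in step 9 (drawn 2,3-anti) becomes the ketene carbon in step 11, so its configuration is inconsequential.

**Step 1**
Reactants: 1 methacrolein; 2 1-methoxy-1,3-bis(trimethylsilyloxy)buta-1,3-diene
Product: 3 methyl (5R)-5-hydroxy-6-methyl-3-oxohept-6-enoate
Conditions: Ti(OiPr)4 (cat.), (R)-BINOL (cat.; the ligand enantiomer is chosen to give the 5R alcohol), 4 Å MS, THF, −78 °C to rt; then TFA, THF/H2O, 0 °C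
Reagents that add atoms: none
Why: Catalytic asymmetric vinylogous Mukaiyama aldol addition, in which the γ-carbon of the bis-silyl dienolate adds to the aldehyde bound to the chiral titanium–BINOL complex, whose open face sets the carbinol centre, and acid then removes both silyl groups.

**Step 2**
Reactants: 3
Product: 5 (4R,6R)-4-hydroxy-6-(prop-1-en-2-yl)oxan-2-one (4,6-cis), via anti-diol ester 4 (not isolated)
Conditions: Me4NBH(OAc)3, MeCN/AcOH, −30 °C; then PPTS (cat.), toluene, 60 °C
Reagents that add atoms: none
Why: Evans–Saksena reduction, in which boron bound to the C-5 hydroxyl delivers hydride internally to give the 1,3-anti diol, and the δ-hydroxy ester then lactonises under mild acid.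

**Step 3**
Reactants: 5
Product: 6 (4,6-cis)-4-hydroxy-3-methyl-6-(prop-1-en-2-yl)oxan-2-one with 3-CH3 trans to 4-OH
Conditions: LDA (2.2 equiv), THF, −78 to −40 °C; MeI, DMPU; then H2O
Reagents that add atoms: iodomethane, CI
Why: Fráter–Seebach alkylation of the alkoxide–enolate dianion, in which the electrophile enters the lactone enolate trans to the neighbouring oxido group.

**Step 4**
Reactants: 6
Product: 7 4-hydroxy-3-(hydroxymethyl)-3-methyl-6-(prop-1-en-2-yl)oxan-2-one with CH2OH trans and CH3 cis to 4-OH
Conditions: LDA (2.2 equiv), THF, −78 °C; CH2O (gas, from paraformaldehyde), −78 °C; then H2O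
Reagents that add atoms: formaldehyde, C=O
Why: Second Fráter–Seebach reaction (aldol addition to monomeric formaldehyde), in which attack again occurs trans to the oxido group, so the quaternary centre forms with hydroxymethyl trans and methyl cis to the 4-oxygen.

**Step 5**
Reactants: 7
Product: 8 isopropylidene acetal of 7 (1,3-dioxane trans-fused to the lactone)
Conditions: Me2C(OMe)2, PPTS (cat.), CH2Cl2, rt
Reagents that add atoms: 2,2-dimethoxypropane, COC(C)(C)OC
Why: Acid-catalysed transacetalisation of the 1,3-diol to the six-membered acetonide, which masks both oxygens with one group.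

**Step 6**
Reactants: 8
Product: 9 lactol of 8 (anomer mixture)
Conditions: DIBAL-H (1.2 equiv), CH2Cl2, −78 °C
Reagents that add atoms: none
Why: Partial reduction of the lactone, because the tetrahedral aluminate is stable at low temperature and gives the lactol on work-up.

**Step 7**
Reactants: 9; 10 diethyl (4-methoxybenzyl)phosphonate
Product: 11 allylic alcohol carrying the (E)-4-methoxystyryl group on the quaternary dioxane carbon
Conditions: NaH, THF, 0 to 65 °C
Reagents that add atoms: none
Why: Horner–Wadsworth–Emmons olefination of the ring-opened hydroxy aldehyde, in which the benzylic phosphonate anion gives the E alkene and the former ring oxygen is released as the free secondary alcohol.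

**Step 8**
Reactants: 11
Product: 12 tert-butyldimethylsilyl ether of 11
Conditions: TBSOTf, 2,6-lutidine, CH2Cl2, −78 to 0 °C
Reagents that add atoms: tert-butyldimethylsilyl triflate, CC(C)(C)[Si](C)(C)OS(=O)(=O)C(F)(F)F
Why: Silylation of the hindered secondary alcohol with the silyl triflate and a non-nucleophilic base; the acetonide is untouched.

**Step 9**
Reactants: 12
Product: 13 primary alcohol (2-methyl, 2,3-anti)
Conditions: 9-BBN, THF, 0 °C to rt; then NaOH, H2O2
Reagents that add atoms: hydrogen peroxide, OO
Why: Anti-Markovnikov hydroboration–oxidation, in which 9-BBN selects the 1,1-disubstituted alkene over the hindered styryl alkene and A(1,3) strain favours the anti product.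

**Step 10**
Reactants: 13
Product: 14 carboxylic acid
Conditions: TEMPO (cat.), PhI(OAc)2, MeCN/H2O, rt
Reagents that add atoms: water, O
Why: Oxoammonium-mediated oxidation of the primary alcohol through the aldehyde hydrate to the acid, under conditions that leave the alkene, silyl ether and acetal intact.

**Step 11**
Reactants: 14
Product: 17 7-anti-(4-methoxyphenyl)bicyclo[4.1.1]octan-8-one (silyl ether, acetonide), via acid chloride 15 (not isolated), via ketene 16 (not isolated)
Conditions: 1-chloro-N,N,2-trimethylprop-1-en-1-amine, CH2Cl2, 0 °C to rt; then slow addition to Et3N, toluene, 110 °C, high dilution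
Reagents that add atoms: none
Why: Intramolecular ketene–alkene [2+2] cycloaddition, in which the ketene carbonyl carbon bonds to the tether-side alkene carbon while charge builds at the anisyl-stabilised carbon, so closure is crossed and gives the cyclobutanone and the seven-membered ring; the E alkene places the aryl anti to the four-carbon bridge, and the trans-fused dioxane plus the preference of the pseudo-axial methyl of the quaternary carbon to face the flat ketene C=O should select the alkene face.

**Step 12**
Reactants: 17
Product: 18 keto acid (CO2H anti on the cyclobutane CH)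
Conditions: RuCl3·xH2O (cat.), NaIO4, CCl4/MeCN/H2O, rt
Reagents that add atoms: sodium periodate, [Na+].[O-]I(=O)(=O)=O; water, O
Why: RuO4-mediated oxidative degradation of the electron-rich arene (aryl as carboxyl surrogate), which leaves the ipso carbon as CO2H with retention at the cyclobutane CH.

**Step 13**
Reactants: 18
Product: 19 N-aziridinyl imine of the cyclobutanone (acid retained)
Conditions: 1-amino-2-phenylaziridine, EtOH, 0 °C to rt
Reagents that add atoms: 1-amino-2-phenylaziridine, NN1CC1c1ccccc1
Why: Hydrazone formation, in which the strained and therefore reactive cyclobutanone condenses with the N-amino group.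

**Step 14**
Reactants: 19
Product: 20 Se-phenyl selenoester
Conditions: N-(phenylselanyl)phthalimide, Bu3P, CH2Cl2, −20 °C to rt
Reagents that add atoms: N-(phenylselanyl)phthalimide, O=C1N([Se]c2ccccc2)C(=O)c2ccccc12
Why: Phosphine-mediated selenoesterification (acyloxyphosphonium, then selenolate attack) under neutral conditions that keep the aziridinyl imine intact.

**Step 15**
Reactants: 20; 21 propene
Product: 24 tricyclic ketone (silyl ether, acetonide), via acyl radical 22 (not isolated), via alkyl radical 23 (not isolated)
Conditions: Bu3SnH (slow addition), AIBN (cat.), propene (large excess, sealed vessel), benzene, 80 °C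
Reagents that add atoms: none
Why: Proposed new method: a tin-mediated radical chain in which Bu3Sn• abstracts PhSe from the selenoester, the nucleophilic acyl radical adds to the CH2 end of propene (first new bond, C(=O)–CH2), and the secondary alkyl radical closes onto the carbon of the N-aziridinyl imine (second new bond, CH(CH3)–cyclobutane C), after which the aminyl radical opens the aziridine, loses styrene and N2, and the bridgehead radical is reduced by Bu3SnH. The closest known reaction types are the intermolecular addition of selenoester-derived acyl radicals to alkenes and the cyclisation of carbon radicals onto N-aziridinyl imines with loss of styrene and N2; their union as an intermolecular annulation onto a cyclobutanone hydrazone has not been shown. The six-membered ring closes in the 6-exo mode across the cyclobutane, which is possible because the acyl carbon and the C=N carbon are held 1,3-cis and anti to the four-carbon bridge, and the former C=N carbon becomes the unsubstituted bridgehead CH. The CH(CH3) centre is set in the ring closure, where the methyl of the planar radical turns away from the methyl on the neighbouring quaternary cyclobutane carbon and ends on the side of the cyclobutane CH bridge, as in the target; the bridgehead CH has only one possible configuration. The step needs acyl addition at the terminal alkene carbon (steric and polar control), capture of propene faster than reduction or decarbonylation (propene in large excess, low stannane concentration), and cyclisation faster than telomerisation (transannular proximity).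

**Step 16**
Reactants: 24
Product: 25 diol (secondary OH and CH2OH free, silyl ether kept)
Conditions: AcOH/H2O/THF (3:1:1), 40 °C
Reagents that add atoms: none
Why: Acid hydrolysis of the acetonide, which the hindered secondary TBS ether should survive.

**Step 17**
Reactants: 25
Product: 26 primary acetate
Conditions: Ac2O (1.1 equiv), 2,4,6-collidine, CH2Cl2, −20 to 0 °C
Reagents that add atoms: acetic anhydride, CC(=O)OC(C)=O
Why: Selective acetylation, because the primary hydroxyl reacts faster than the secondary neopentyl hydroxyl.

**Step 18**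
Reactants: 26; 27 angelic acid
Product: 28 angelate (silyl ether kept)
Conditions: 2,4,6-trichlorobenzoyl chloride, Et3N, toluene, rt; then 26, 80 °C
Reagents that add atoms: none
Why: Yamaguchi esterification through the mixed anhydride, run without a nucleophilic catalyst so that the Z double bond is not isomerised.

**Step 19**
Reactants: 28
Product: 29 target CNP0212099.1
Conditions: HF·pyridine, pyridine/THF, 0 °C to rt
Reagents that add atoms: none
Why: Fluoride-mediated desilylation under buffered conditions that leave the acetate, the angelate and the ketone untouched.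

**Compound list**
1 | methacrolein | CC(=C)C=O | starting material
2 | 1-methoxy-1,3-bis(trimethylsilyloxy)buta-1,3-diene | COC(=CC(=C)O[Si](C)(C)C)O[Si](C)(C)C | starting material
3 | methyl (5R)-5-hydroxy-6-methyl-3-oxohept-6-enoate | COC(=O)CC(=O)C[C@@H](O)C(C)=C | intermediate
4 | methyl (3R,5R)-3,5-dihydroxy-6-methylhept-6-enoate (1,3-anti) | COC(=O)C[C@H](O)C[C@@H](O)C(C)=C | intermediate (not isolated)
5 | (4R,6R)-4-hydroxy-6-(prop-1-en-2-yl)oxan-2-one | O=C1C[C@H](O)C[C@H](C(C)=C)O1 | intermediate
6 | 3-methyl lactone, CH3 trans to 4-OH | O=C1[C@@H](C)[C@H](O)C[C@H](C(C)=C)O1 | intermediate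
7 | 3-(hydroxymethyl)-3-methyl lactone, CH2OH trans and CH3 cis to 4-OH | O=C1[C@@](C)(CO)[C@H](O)C[C@H](C(C)=C)O1 | intermediate
8 | acetonide lactone (dioxane trans-fused to the lactone) | O=C1[C@@]2(C)COC(C)(C)O[C@@H]2C[C@H](C(C)=C)O1 | intermediate
9 | lactol of 8 | OC1[C@@]2(C)COC(C)(C)O[C@@H]2C[C@H](C(C)=C)O1 | intermediate
10 | diethyl (4-methoxybenzyl)phosphonate | CCOP(=O)(Cc1ccc(OC)cc1)OCC | starting material
11 | 1-[5-((E)-4-methoxystyryl)-2,2,5-trimethyl-1,3-dioxan-4-yl]-3-methylbut-3-en-2-ol | C=C(C)[C@H](O)C[C@H]1OC(C)(C)OC[C@]1(C)/C=C/c2ccc(OC)cc2 | intermediate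
12 | TBS ether of 11 | C=C(C)[C@H](O[Si](C)(C)C(C)(C)C)C[C@H]1OC(C)(C)OC[C@]1(C)/C=C/c2ccc(OC)cc2 | intermediate
13 | primary alcohol (2,3-anti) | OC[C@H](C)[C@H](O[Si](C)(C)C(C)(C)C)C[C@H]1OC(C)(C)OC[C@]1(C)/C=C/c2ccc(OC)cc2 | intermediate
14 | 2-methyl-3-silyloxy carboxylic acid | OC(=O)[C@H](C)[C@H](O[Si](C)(C)C(C)(C)C)C[C@H]1OC(C)(C)OC[C@]1(C)/C=C/c2ccc(OC)cc2 | intermediate
15 | acid chloride of 14 | ClC(=O)[C@H](C)[C@H](O[Si](C)(C)C(C)(C)C)C[C@H]1OC(C)(C)OC[C@]1(C)/C=C/c2ccc(OC)cc2 | intermediate (not isolated)
16 | methyl ketene from 15 | O=C=C(C)[C@H](O[Si](C)(C)C(C)(C)C)C[C@H]1OC(C)(C)OC[C@]1(C)/C=C/c2ccc(OC)cc2 | intermediate (not isolated)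
17 | 7-anti-(4-methoxyphenyl)-bridgehead-methyl bicyclo[4.1.1]octan-8-one, silyl ether, acetonide | O1[C@@H]2C[C@@H](O[Si](C)(C)C(C)(C)C)[C@]3(C)C(=O)[C@@H]([C@H]3c4ccc(OC)cc4)[C@@]2(C)COC1(C)C | intermediate
18 | 8-oxobicyclo[4.1.1]octane-7-anti-carboxylic acid | O1[C@@H]2C[C@@H](O[Si](C)(C)C(C)(C)C)[C@]3(C)C(=O)[C@@H]([C@H]3C(=O)O)[C@@]2(C)COC1(C)C | intermediate
19 | N-(2-phenylaziridin-1-yl)imine of 18 | O1[C@@H]2C[C@@H](O[Si](C)(C)C(C)(C)C)[C@]3(C)C(=NN4CC4c5ccccc5)[C@@H]([C@H]3C(=O)O)[C@@]2(C)COC1(C)C | intermediate
20 | Se-phenyl selenoester of 19 | O1[C@@H]2C[C@@H](O[Si](C)(C)C(C)(C)C)[C@]3(C)C(=NN4CC4c5ccccc5)[C@@H]([C@H]3C(=O)[Se]c6ccccc6)[C@@]2(C)COC1(C)C | intermediate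
21 | propene | CC=C | starting material
22 | acyl radical from 20 | O1[C@@H]2C[C@@H](O[Si](C)(C)C(C)(C)C)[C@]3(C)C(=NN4CC4c5ccccc5)[C@@H]([C@H]3[C]=O)[C@@]2(C)COC1(C)C | intermediate (not isolated)
23 | 3-oxoalkyl radical after propene capture | O1[C@@H]2C[C@@H](O[Si](C)(C)C(C)(C)C)[C@]3(C)C(=NN4CC4c5ccccc5)[C@@H]([C@H]3C(=O)C[CH]C)[C@@]2(C)COC1(C)C | intermediate (not isolated)
24 | tricyclic ketone, silyl ether, acetonide | O1[C@@H]2C[C@@H](O[Si](C)(C)C(C)(C)C)[C@]3(C)[C@@H]4[C@@H]([C@H]3C(=O)C[C@H]4C)[C@@]2(C)COC1(C)C | intermediate
25 | diol, silyl ether | O[C@@H]1C[C@@H](O[Si](C)(C)C(C)(C)C)[C@]2(C)[C@@H]3[C@@H]([C@H]2C(=O)C[C@H]3C)[C@@]1(C)CO | intermediate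
26 | primary acetate, silyl ether | O[C@@H]1C[C@@H](O[Si](C)(C)C(C)(C)C)[C@]2(C)[C@@H]3[C@@H]([C@H]2C(=O)C[C@H]3C)[C@@]1(C)COC(C)=O | intermediate
27 | angelic acid, (Z)-2-methylbut-2-enoic acid | C/C=C(/C)C(=O)O | starting material
28 | angelate acetate, silyl ether | C/C=C(/C)C(=O)O[C@@H]1C[C@@H](O[Si](C)(C)C(C)(C)C)[C@]2(C)[C@@H]3[C@@H]([C@H]2C(=O)C[C@H]3C)[C@@]1(C)COC(C)=O | intermediate
29 | CNP0212099.1 | C/C=C(/C)C(=O)O[C@@H]1C[C@@H](O)[C@]2(C)[C@@H]3[C@@H]([C@H]2C(=O)C[C@H]3C)[C@@]1(C)COC(C)=O | target

Total steps: 19. Longest linear sequence: 19 steps (1 to 29).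

**Steps most likely to fail**

1. Step 15 (proposed new method). The acyl radical may be reduced or lose CO before it captures propene, the alkyl radical may be trapped or add a second propene before it closes onto the C=N carbon, or the stannyl radical may attack the hydrazone. The fallback uses only known reactions and sets out from 18.
 - NaBH4 (MeOH, 0 °C) reduces the cyclobutanone to the hydroxy acid F1 (either carbinol epimer serves).
 - EDC/HOBt coupling with MeNHOMe·HCl gives the Weinreb amide F2.
 - (E)-Prop-1-enyllithium (excess, THF, −78 °C) gives the hydroxy (E)-enone F3.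
 - 1,1'-Thiocarbonyldiimidazole (DMAP, 1,2-dichloroethane, 60 °C) gives the imidazolyl thiocarbonate F4.
 - Bu3SnH/AIBN (benzene, 80 °C, slow addition) generates the cyclobutyl radical (Barton–McCombie mode), which closes 6-endo onto the enone β-carbon with the methyl again turned away from the bridge methyl. It comes back to the route at 24.

2. Step 11. The ketene may oligomerise because the tether closes a seven-membered ring, the cycloaddition may close in the fused sense or on the wrong alkene face, or silanolate may be lost by β-elimination during dehydrochlorination. The fallback changes the reacting species to a cationic keteniminium ion and sets out from 14.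
 - Coupling with dimethylamine (EDC, HOBt) gives the dimethylamide F5.
 - Tf2O and 2,6-di-tert-butyl-4-methylpyridine (1,2-dichloroethane, rt to 80 °C) give the keteniminium triflate F6.
 - F6 closes by intramolecular [2+2] to the cyclobutaniminium triflate F7.
 - Aqueous NaHCO3 hydrolyses the iminium salt. It comes back to the route at 17.

3. Step 18. Acylation of the neopentyl secondary alcohol may be slow, the activated angelate may isomerise from Z to E, and the neighbouring acetate may migrate. The fallback builds the Z double bond on the ester and sets out from 26.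
 - 2-(Diphenoxyphosphoryl)propanoic acid with DCC/DMAP (CH2Cl2, rt) gives the phosphonopropionate ester F8.
 - NaH and acetaldehyde (THF, −78 to 0 °C) give the Z alkene in a Z-selective Horner–Wadsworth–Emmons reaction with the diaryl phosphonate. It comes back to the route at 28.

**Further compounds**
F1 | step 15 | hydroxy acid from reduction of 18 | O1[C@@H]2C[C@@H](O[Si](C)(C)C(C)(C)C)[C@]3(C)C(O)[C@@H]([C@H]3C(=O)O)[C@@]2(C)COC1(C)C
F2 | step 15 | hydroxy Weinreb amide | O1[C@@H]2C[C@@H](O[Si](C)(C)C(C)(C)C)[C@]3(C)C(O)[C@@H]([C@H]3C(=O)N(C)OC)[C@@]2(C)COC1(C)C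
F3 | step 15 | hydroxy (E)-propenyl ketone | O1[C@@H]2C[C@@H](O[Si](C)(C)C(C)(C)C)[C@]3(C)C(O)[C@@H]([C@H]3C(=O)/C=C/C)[C@@]2(C)COC1(C)C
F4 | step 15 | imidazolyl thiocarbonate of F3 | O1[C@@H]2C[C@@H](O[Si](C)(C)C(C)(C)C)[C@]3(C)C(OC(=S)n4ccnc4)[C@@H]([C@H]3C(=O)/C=C/C)[C@@]2(C)COC1(C)C
F5 | step 11 | N,N-dimethylamide of 14 | CN(C)C(=O)[C@H](C)[C@H](O[Si](C)(C)C(C)(C)C)C[C@H]1OC(C)(C)OC[C@]1(C)/C=C/c2ccc(OC)cc2
F6 | step 11 | keteniminium triflate | C[N+](C)=C=C(C)[C@H](O[Si](C)(C)C(C)(C)C)C[C@H]1OC(C)(C)OC[C@]1(C)/C=C/c2ccc(OC)cc2.[O-]S(=O)(=O)C(F)(F)F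
F7 | step 11 | cyclobutaniminium triflate | O1[C@@H]2C[C@@H](O[Si](C)(C)C(C)(C)C)[C@]3(C)C(=[N+](C)C)[C@@H]([C@H]3c4ccc(OC)cc4)[C@@]2(C)COC1(C)C.[O-]S(=O)(=O)C(F)(F)F
F8 | step 18 | 2-(diphenoxyphosphoryl)propanoate of 26 | CC(C(=O)O[C@@H]1C[C@@H](O[Si](C)(C)C(C)(C)C)[C@]2(C)[C@@H]3[C@@H]([C@H]2C(=O)C[C@H]3C)[C@@]1(C)COC(C)=O)P(=O)(Oc4ccccc4)Oc5ccccc5
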